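All runs are calculated for an exercise; noise was put on by code.

**The vessel.** The vessel starts at [E] = 1.5 M and takes a whole Z charge of 1.50 M over 50 s; the amber run is this flask followed so far, and the grey run carries half the Z.

| flask | E | Z | remark | time |
|---|---|---|---|---|
| amber | 1.5 M | 1.5 M (fed, over 50 s) | the very flask that is asked about, followed so far; the fed solution adds 0.25 times the starting volume |  |
| grey | 1.5 M | 0.75 M (fed, over 50 s) | run made earlier; the fed solution adds 0.25 times the starting volume |  |
| flask | 1.5 M | 1.50 M (fed, over 50 s) | the fed solution adds 0.25 times the starting volume | 80 min |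

| run | time / min | E / % | J / % | D / % |
|---|---|---|---|---|
| amber | 6.00 | 38 | 11 | 13 |
| amber | 12.0 | 40 | 5 | 18 |
| amber | 20.0 | 38 | 5 | 14 |
| amber | 25.0 | 41 | 1 | 16 |
| amber | 30.0 | 41 | 4 | 15 |
| grey | 6.00 | 63 | 10 | 11 |
| grey | 12.0 | 65 | 7 | 10 |
| grey | 25.0 | 63 | 4 | 13 |
| grey | 40.0 | 64 | 2 | 15 |
| grey | 80.0 | 65 | 2 | 16 |

(standard deviation of a reading: 1.5 percentage points)

- amount of E at 80 min, in percent of the E charged
- amount of J at 80 min, in percent of the E charged
- amount of D at 80 min, in percent of the E charged
- amount of Q at 80 min, in percent of the E charged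

- charges are per starting volume, the dose included; the dosed solution carries all of it
- the earlier runs were read with a standard deviation of 1.5 percentage points
- steps thought possible: E + Z <-> J; E + Z -> D; Z + J -> Q; Z + D -> Q; J <-> L

**Pairing rule.** Follow one Z: it ends on an E, and a Q holds two Z on one E, while J, D and L hold one. So each Q leaves one E unreached, and with free Z negligible, E minus Q equals one minus charged [Z] over charged [E], the pairing excess 0% of the E charged. Amber E stays level from 38% to 41%, so free Z is taken as negligible, an assumption.

**Two ways.** Amber E averages 39.6%, so pairing gives Q = 39.6%. Counting E instead, by subtracting mean E, J and D from the whole, gives 40.0%. They part by 0.4 percentage points, with readings scattered by 1.5 points.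

**Which cheats.** The count holds L inside Q. At 80.0 min the grey count gives 17.0%, and pairing, with its excess of 50.0%, gives 15.0%. Pairing is therefore the one to use for Q.

**The reckoning.** For amber at 80 min, this reckoning takes E and Q at 39.6% each and J at the late grey 2%, which leaves D with L at 18.8%.

**The result.** The forecast differs slightly in its figures, with E 40%, J 1%, D 18% and Q 41%, and it too has it that “E then holds flat”. The flask gives E 41.5%, J 0.471%, D 16.3% and Q 41.2%.

    E + Z ⇌ J (K = 2.10 M⁻¹, k = 0.00810 M⁻¹ s⁻¹)
    E + Z → D (k = 0.00240 M⁻¹ s⁻¹)
    Z + J → Q (k = 0.0190 M⁻¹ s⁻¹)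
    Z + D → Q (k = 0.00400 M⁻¹ s⁻¹)
    J ⇌ L (K = 1.20, k = 0.00590 s⁻¹)

**What stands.** At 80 min the half-life of E by E + Z into D is 21 h. Z is the limiting reagent, with 0.32% of its charge left against 41% of E, and E stands 0.30 points above Q. E moves by 5 points at a Z charge of 1.34 M or 1.66 M. For a neighbour flask charged with 0.38 M of Z, pairing gives an excess of 74.7%; it holds E 81.1% and Q 6.23%, a difference of 75 points.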